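At early times the run with more partner holds more product: at 0.625 d the oak run, with 4.00 times the partner of the maple run, already holds 16.6% of product against 4.60% in maple. So you reach for the bench rule: the partner is the limiting reagent, one partner per product, and the reaction stops when the partner is used up. For your flask that rule promises 55.0% of the substrates charged.

| flask | left-handed substrate | right-handed substrate | partner | precatalyst | remark | time |
|---|---|---|---|---|---|---|
| maple | 0.020 M | 0.020 M | 0.011 M | 0.50 mM | run made earlier |  |
| oak | 0.020 M | 0.020 M | 0.044 M | 0.50 mM | run made earlier |  |
| flask | 0.020 M | 0.020 M | 0.0220 M | 0.50 mM |  | 10 d |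

| run | time / d | left-handed product / % | right-handed product / % | left-handed substrate / % |
|---|---|---|---|---|
| maple | 0.625 | 3.7 | 0.9 | 46.0 |
| maple | 1.04 | 6.9 | 5.4 | 44.8 |
| maple | 1.67 | 5.6 | 6.4 | 41.0 |
| maple | 3.00 | 7.6 | 6.5 | 39.8 |
| maple | 5.00 | 9.2 | 7.3 | 37.2 |
| maple | 8.00 | 6.7 | 10.2 | 36.5 |
| oak | 0.625 | 8.8 | 7.8 | 39.8 |
| oak | 1.04 | 9.4 | 8.4 | 35.8 |
| oak | 1.67 | 10.5 | 9.1 | 36.9 |
| oak | 3.00 | 10.5 | 9.4 | 36.4 |
| oak | 5.00 | 9.5 | 9.8 | 36.0 |
| oak | 8.00 | 8.4 | 8.1 | 36.4 |

(readings scatter by 1 percentage point)

1. excess of left-handed product over right-handed product in the product at 5.0 h
2. excess of left-handed product over right-handed product in the product at 10 d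
3. part of the left-handed substrate and right-handed substrate charged together that has reacted at 10 d

- free catalyst is single-handed; left-handed substrate and right-handed substrate are mirror images of each other, charged as a racemate, each of them at the stated concentration
- what was read earlier has a scatter of 1 percentage point, one standard deviation
- an excess is below zero if the other one leads

Oak refutes the rule. Its partner exceeds both substrates together, yet over its last four readings the products average 18.8%. So try the catalyst as the limit, and define the turnover number, the product made per precatalyst charged. Oak gives a reading of 15.1.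

The border of the bench rule is the ratio of partner charged to what the catalyst can turn over, and the rule is in play where that ratio is below one. On the oak reading it is 1.46 for maple and 2.92 for your flask, so in both the partner charged exceeds the capacity reckoned for the catalyst.

Your flask has oak's substrates and precatalyst, so I reckon 18.8% reacted. Over the same readings oak's left-handed substrate has lost 13.6%, so in this reckoning the unread right-handed substrate supplies the remainder, 5.20%.

The forecast gives excesses of 22% at 5.0 h and 0% at 10 d, with 28% reacted at 10 d, and it reads the plateau as “a reversible reaction, with the partner acting kinetically and not limiting the yield”.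

The flask gives 19.0% reacted, with excesses of 39.5% at 5.0 h and 0% at 10 d.

    left-handed product ⇌ right-handed product (k = 0.0570 h⁻¹)
    partner + precatalyst → free catalyst + spent reagent (k = 3.60 L mol⁻¹ h⁻¹)
    partner + free catalyst → spent catalyst (k = 20.0 L mol⁻¹ h⁻¹)
    partner + free catalyst + right-handed substrate → free catalyst + right-handed product (k = 4300 L² mol⁻² h⁻¹)
    partner + free catalyst + left-handed substrate → free catalyst + left-handed product (k = 13000 L² mol⁻² h⁻¹)

At 10.0 d spent catalyst stands at >99.9% of the catalyst charged, while 61% of the partner remains. The flask's own turnover number comes to 15.2. Applied to a neighbour flask charged with 2.0 × 10⁻⁴ M of precatalyst, the oak reading of 15.1 gives 7.53% reacted, and that neighbour gives 8.20%.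

The runs come from a simulation with made-up constants, and the scatter is random.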